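(The earlier runs and the new flask come from a simulation with made-up constants; scatter was added.)

I decide to follow this flask through the coupling partner, which no reading shows, and not through the substrate.

common to all: substrate 20 mM

| charge | coupling partner | remark | time |
|---|---|---|---|
| gamma | 5 equiv | the very flask that is asked about, followed so far |  |
| zeta | 7.5 equiv | run made earlier |  |
| flask | 5.00 equiv |  | 4.0 d |

gamma run (percent of the substrate charged)

| time / h | substrate / % | mono adduct / % | double product / % |
|---|---|---|---|
| 2.50 | 87.2 | 13.6 | 1.0 |
| 5.00 | 81.3 | 18.1 | 0.7 |
| 6.00 | 79.6 | 20.3 | 0 |
| 10.0 | 76.0 | 24.0 | 0.2 |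
| 12.0 | 75.1 | 24.1 | 0.2 |

zeta run (percent of the substrate charged)

| time / d | substrate / % | mono adduct / % | double product / % |
|---|---|---|---|
| 0.333 | 67.6 | 31.8 | 0.4 |
| 0.625 | 65.2 | 34.4 | 0.8 |
| 1.04 | 64.2 | 35.5 | 0.9 |
| 2.00 | 63.9 | 35.7 | 1.0 |
| 4.00 | 64.7 | 34.5 | 1.9 |

(each reading ± 0.5 percentage points)



- how much substrate there is at 4.0 d, in percent of the substrate charged
- how much mono adduct there is at 4.0 d, in percent of the substrate charged
- how much double product there is at 4.0 d, in percent of the substrate charged
- how much tris adduct there is at 4.0 d, in percent of the substrate charged

The gamma run is this flask so far. I take as its pace the fall of ln c(substrate) per hour, the pseudo-first-order rate constant of the substrate: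

pace, first window = 0.0548 h⁻¹

pace, second window = 0.0280 h⁻¹

The first window stands for the first instants of the addition. By the middle of the gamma run the pace is about half, a reading that gives it a half-time of 2.58 h. The logarithm already allows for the lost substrate, so I read this as c(coupling partner) falling. Yet the substrate plateau of the zeta run, read as the mean of its last 3 readings, is 64.3%, which binds 4.76% of the zeta partner charge. I take it that the rest goes elsewhere, unseen; a balance is the other reading, and I do not exclude it.

For the end of this flask, the half-time is short against 4.0 d, so the substrate should stand at its stop. The total fall of ln c(substrate) per unit of c(coupling partner) charged I call the reach: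

reach = ln(charged substrate / plateau substrate) / c(coupling partner charged) = 2.95 M⁻¹

substrate at the end = charged substrate × exp(−reach × c(coupling partner charged)) = 74.5%

My reckoning leaves about 25.5% as mono adduct, with double product near its last gamma reading of 0.2% and tris adduct, which is not among the readings, taken as nil.

The forecast differs from mine. It says “this looks like a reversible addition” and gives substrate 72.5%, mono adduct 26.3%, double product 1% and tris adduct 0.2%.

The flask gives substrate 74.3%, mono adduct 25.3%, double product 0.339% and tris adduct 0%, so the forecast stands within its margins.

    coupling partner → decomposed reagent (k = 0.230 h⁻¹)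
    substrate + coupling partner → mono adduct (k = 0.720 M⁻¹ h⁻¹)
    coupling partner + double product → tris adduct (k = 0.0530 M⁻¹ h⁻¹)
    coupling partner + tris adduct → tetra adduct (k = 0.0210 M⁻¹ h⁻¹)
    coupling partner + mono adduct → double product (k = 0.0620 M⁻¹ h⁻¹)

In this flask at the start the coupling partner goes to decomposed reagent 16 times faster than into mono adduct. This flask's own reach is 2.97 M⁻¹. Carried to the same recipe with 80 mM of substrate at the same equivalents and time, the zeta reach gives 30.8% substrate, and that flask holds 34.0%.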